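The route rests on one cut: the C2–C1' bond of the flavanone, made while ring C (O1, C2, C3, C4, C4a, C8a) is still folded up as a benzofuran. C2 sits next to O1 and β to the C4 carbonyl. The 4-oxochroman-2-yl radical is therefore the opened form of a cyclopropanol fused to a dihydrobenzofuran. In the key step, photoredox oxidation of racemic cyclopropanol 9 breaks the shared C2–C4 bond and the five-membered ring grows into ring C. A chiral nickel catalyst couples the radical with aryl bromide 5, which already carries the 3'–8'' biaryl bond and the protected apigenin unit, setting (2S).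

Key step: step 6

Assumption: the 3'–8'' biaryl axis carries no descriptor in the structure and is treated as configurationally undefined; the ligand in step 6 is used as the enantiomer that delivers (2S), both antipodes being equally available.

Step 1
Reactants: 1 apigenin
Product: 2 5,7,4'-tri-O-benzylapigenin
Conditions: BnBr (excess), K2CO3, DMF, 80 °C
Reagents that add atoms: benzyl bromide, BrCc1ccccc1
Why: Williamson ether synthesis; excess benzyl bromide and heat also alkylate the hydrogen-bonded 5-OH, so all three phenols carry groups that a single Lewis acid removes at the end.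

Step 2
Reactants: 2 5,7,4'-tri-O-benzylapigenin
Product: 3 8-iodo-5,7,4'-tri-O-benzylapigenin
Conditions: NIS, TFA (cat.), MeCN/CH2Cl2, rt
Reagents that add atoms: N-iodosuccinimide, O=C1CCC(=O)N1I
Why: Electrophilic aromatic iodination; ring A of the flavone is the most electron-rich ring, and C8 is attacked because C6 is shielded on both sides by benzyloxy groups.

Step 3
Reactants: 3 8-iodo-5,7,4'-tri-O-benzylapigenin; 4 (5-bromo-2-methoxyphenyl)boronic acid
Product: 5 8-(5-bromo-2-methoxyphenyl)-5,7,4'-tri-O-benzylapigenin
Conditions: Pd(PPh3)4 (5 mol %), K2CO3, DME/H2O, 85 °C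
Reagents that add atoms: none
Why: Suzuki–Miyaura coupling; zerovalent palladium inserts into the carbon–iodine bond of 3 much faster than into the carbon–bromine bond of 4 or 5, so the 3'–8'' biaryl bond forms and the bromide survives as the handle for step 6.

Step 4
Reactants: 6 4,6-dimethoxybenzofuran-3(2H)-one
Product: 7 4,6-dimethoxy-3-(trimethylsilyloxy)benzofuran
Conditions: TMSOTf, Et3N, CH2Cl2, 0 °C
Reagents that add atoms: trimethylsilyl triflate, C[Si](C)(C)OS(=O)(=O)C(F)(F)F
Why: Silyl enol ether formation by soft enolisation, driven by the gain of benzofuran aromaticity, exposes the furan C2=C3 bond as an electron-rich dioxygenated alkene.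

Step 5
Reactants: 7 4,6-dimethoxy-3-(trimethylsilyloxy)benzofuran
Product: 9 rac-4,6-dimethoxy-1a,6b-dihydro-1H-cyclopropa[b]benzofuran-6b-ol, via trimethylsilyl ether 8 (not isolated)
Conditions: Et2Zn, CH2I2, CH2Cl2, 0 °C; then MeOH, K2CO3 (cat.), 0 °C, short contact
Reagents that add atoms: diiodomethane, ICI
Why: Simmons–Smith cyclopropanation (Furukawa variant) of a silyl enol ether, the electrophilic zinc carbenoid adding to the most electron-rich double bond; the cis ring fusion is enforced by geometry, the product is racemic, which is harmless because both stereocentres vanish in step 6, and methanolysis frees the cyclopropanol.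

Step 6
Reactants: 5 8-(5-bromo-2-methoxyphenyl)-5,7,4'-tri-O-benzylapigenin; 9 rac-4,6-dimethoxy-1a,6b-dihydro-1H-cyclopropa[b]benzofuran-6b-ol
Product: 11 (2S)-2-{3-[5,7-bis(benzyloxy)-2-(4-benzyloxyphenyl)-4-oxo-4H-chromen-8-yl]-4-methoxyphenyl}-5,7-dimethoxychroman-4-one, via 5,7-dimethoxy-4-oxochroman-2-yl radical 10 (not isolated)
Conditions: NiBr2·glyme (10 mol %), chiral 2,2'-bi(imidazoline) ligand iPr-BiIM (12 mol %, enantiomer giving the (2S) product), [Ir(dF(CF3)ppy)2(dtbbpy)]PF6 (2 mol %), K2HPO4, DMA, blue LED (450 nm), 10 °C
Reagents that add atoms: none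
Why: Proposed new method: the excited iridium photocatalyst oxidises the trioxygenated ring A of 9 and phosphate takes the O–H proton, so the resulting alkoxy radical undergoes β-scission of the C1a–C6b bond shared by the three- and five-membered rings to give the ring-expanded α-oxy radical 10, while zerovalent nickel inserts into the carbon–bromine bond of 5, the divalent aryl nickel species captures 10, reductive elimination from trivalent nickel forms C2–C1', and the reduced photocatalyst returns monovalent nickel to the zerovalent state. The closest known reaction types are the dual photoredox/nickel ring-opening arylation of cyclopropanols to β-aryl ketones, the oxidative Saegusa-type ring expansion of bicyclic cyclopropanols through the internal bond, and the enantioselective nickel arylation of cyclic α-oxy radicals; their union on a cyclopropa[b]benzofuranol has not been shown. Ring C is not closed by a new ring bond but arises by fragmentation of the zero-atom bridge, which merges the dihydrofuran ring (O1, C2, C4, C4a, C8a) and the cyclopropane (C2, C3, C4) into one six-membered ring. The only new stereocentre, C2, is fixed by the chiral ligand on nickel in the capture and reductive-elimination sequence, and the process is enantioconvergent because both stereocentres of racemic 9 are erased in 10. The step needs scission of the internal and not the external cyclopropane bond, which O1 secures by stabilising 10 (a primary radical from external scission would drain into 10 by a Dowd–Beckwith 1,2-acyl shift), and it needs oxidative addition at one site only, which the single carbon–halogen bond of 5 secures. Coupling must also outrun β-hydride loss to the chromone, which fast reductive elimination from trivalent nickel and the low temperature should favour.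

Step 7
Reactants: 11 (2S)-2-{3-[5,7-bis(benzyloxy)-2-(4-benzyloxyphenyl)-4-oxo-4H-chromen-8-yl]-4-methoxyphenyl}-5,7-dimethoxychroman-4-one
Product: 12 (2S)-2-{3-[5,7-dihydroxy-2-(4-hydroxyphenyl)-4-oxo-4H-chromen-8-yl]-4-methoxyphenyl}-5-hydroxy-7-methoxychroman-4-one (CNP0169789.1)
Conditions: BCl3, C6HMe5, CH2Cl2, −78 to 0 °C; then MeOH/H2O
Reagents that add atoms: none
Why: Lewis-acid ether cleavage; BCl3 with pentamethylbenzene as benzyl-cation trap removes the three benzyl ethers, and chelation of boron between the C4 carbonyl and the 5-oxygen cleaves only that methyl ether, while the 7- and 4'-methyl ethers and, at low temperature, the C2 stereocentre should stay untouched.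

Compound list
1 | apigenin, 5,7-dihydroxy-2-(4-hydroxyphenyl)-4H-chromen-4-one | O=c1cc(-c2ccc(O)cc2)oc2cc(O)cc(O)c12 | starting material
2 | 5,7,4'-tri-O-benzylapigenin | O=c1cc(-c2ccc(OCc3ccccc3)cc2)oc2cc(OCc3ccccc3)cc(OCc3ccccc3)c12 | intermediate
3 | 8-iodo-5,7,4'-tri-O-benzylapigenin | O=c1cc(-c2ccc(OCc3ccccc3)cc2)oc2c(I)c(OCc3ccccc3)cc(OCc3ccccc3)c12 | intermediate
4 | (5-bromo-2-methoxyphenyl)boronic acid | COc1ccc(Br)cc1B(O)O | starting material
5 | 8-(5-bromo-2-methoxyphenyl)-5,7,4'-tri-O-benzylapigenin | COc1ccc(Br)cc1-c1c(OCc2ccccc2)cc(OCc2ccccc2)c2c(=O)cc(-c3ccc(OCc4ccccc4)cc3)oc12 | intermediate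
6 | 4,6-dimethoxybenzofuran-3(2H)-one | COc1cc(OC)c2c(c1)OCC2=O | starting material
7 | 4,6-dimethoxy-3-(trimethylsilyloxy)benzofuran | COc1cc(OC)c2c(O[Si](C)(C)C)coc2c1 | intermediate
8 | rac-4,6-dimethoxy-6b-(trimethylsilyloxy)-1a,6b-dihydro-1H-cyclopropa[b]benzofuran (cis-fused, racemic) | COc1cc(OC)c2c(c1)OC1CC12O[Si](C)(C)C | intermediate
9 | rac-4,6-dimethoxy-1a,6b-dihydro-1H-cyclopropa[b]benzofuran-6b-ol (cis-fused, racemic) | COc1cc(OC)c2c(c1)OC1CC12O | intermediate
10 | 5,7-dimethoxy-4-oxochroman-2-yl radical | COc1cc(OC)c2c(c1)O[CH]CC2=O | intermediate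
11 | (2S)-2-{3-[5,7-bis(benzyloxy)-2-(4-benzyloxyphenyl)-4-oxo-4H-chromen-8-yl]-4-methoxyphenyl}-5,7-dimethoxychroman-4-one | COc1cc(OC)c2c(c1)O[C@H](c1ccc(OC)c(-c3c(OCc4ccccc4)cc(OCc4ccccc4)c4c(=O)cc(-c5ccc(OCc6ccccc6)cc5)oc34)c1)CC2=O | intermediate
12 | (2S)-2-{3-[5,7-dihydroxy-2-(4-hydroxyphenyl)-4-oxo-4H-chromen-8-yl]-4-methoxyphenyl}-5-hydroxy-7-methoxychroman-4-one | COc1cc(O)c2c(c1)O[C@H](c1ccc(OC)c(-c3c(O)cc(O)c4c(=O)cc(-c5ccc(O)cc5)oc34)c1)CC2=O | target

Total step count: 7. Longest linear sequence: 5 steps (steps 1, 2, 3, 6, 7).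

Steps most likely to fail

1) Step 6.
- What may go wrong: the alkyl nickel intermediate may lose a β-hydride. Radical 10 may pick up a hydrogen atom before capture. A nickel alkoxide may open the external cyclopropane bond in a two-electron β-carbon elimination. The ligand may discriminate the faces of 10 poorly.
- Fallback: it sets out from 9 and 5, comes back at 11, and uncouples ring expansion from arylation using known chemistry only.
- FeCl3 in DMF at 0 °C (Saegusa-type oxidative ring expansion) takes 9 through the same internal-bond scission to 2-chloro-5,7-dimethoxychroman-4-one F1. NaOAc in MeOH then gives 5,7-dimethoxy-4H-chromen-4-one F2.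
- Borylation of 5 with B2(OH)4, KOAc and Pd(OAc)2/XPhos gives [3-(5,7-bis(benzyloxy)-2-(4-benzyloxyphenyl)-4-oxo-4H-chromen-8-yl)-4-methoxyphenyl]boronic acid F3.
- Rhodium-catalysed asymmetric 1,4-addition of F3 to F2 then delivers 11, with C2 set by the ligand. Conditions: [RhCl(C2H4)2]2, an electron-poor atropisomeric diphosphine of the MeO-BIPHEP family, toluene/H2O, rt. The 2-aryl-substituted enone of the apigenin unit should be inert in this addition.

2) Step 5.
- What may go wrong: the zinc carbenoid may add sluggishly to a double bond that is part of the furan π system. Lewis-acidic zinc salts may desilylate the enol ether or open the cyclopropyl ether before isolation.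
- Fallback: it sets out from 7, comes back at 11, and replaces methylene transfer by halocarbene ring expansion.
- Dibromocarbene (CHBr3, KOtBu, pentane, −20 °C) adds to 7 to give 1,1-dibromo-4,6-dimethoxy-6b-(trimethylsilyloxy)-1a,6b-dihydro-1H-cyclopropa[b]benzofuran F4. On warming, F4 opens through the internal bond to 3-bromo-5,7-dimethoxy-4H-chromen-4-one F5.
- Hydrodebromination with Pd(PPh3)4 and HCO2Na in DMF gives 5,7-dimethoxy-4H-chromen-4-one F2. F2 is joined with F3 by the rhodium-catalysed 1,4-addition described above to reach 11.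

3) Step 7.
- What may go wrong: the Lewis acid may open ring C at the p-methoxybenzylic C2–O1 bond with erosion of configuration. Cleavage of the chelated methyl ether may lag behind debenzylation.
- Fallback: it sets out from 11, comes back at 12, and separates the two tasks under milder conditions.
- Neutral hydrogenolysis (H2, Pd/C, EtOAc/THF, rt) gives (2S)-2-{3-[5,7-dihydroxy-2-(4-hydroxyphenyl)-4-oxo-4H-chromen-8-yl]-4-methoxyphenyl}-5,7-dimethoxychroman-4-one F6.
- MgI2 etherate in THF then removes only the methyl ether chelated to the C4 carbonyl, giving 12.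

Further compounds
F1 | step 6 | 2-chloro-5,7-dimethoxychroman-4-one | COc1cc(OC)c2c(c1)OC(Cl)CC2=O
F2 | step 6 | 5,7-dimethoxy-4H-chromen-4-one | COc1cc(OC)c2c(=O)ccoc2c1
F3 | step 6 | [3-(5,7-bis(benzyloxy)-2-(4-benzyloxyphenyl)-4-oxo-4H-chromen-8-yl)-4-methoxyphenyl]boronic acid | COc1ccc(B(O)O)cc1-c1c(OCc2ccccc2)cc(OCc2ccccc2)c2c(=O)cc(-c3ccc(OCc4ccccc4)cc3)oc12
F4 | step 5 | 1,1-dibromo-4,6-dimethoxy-6b-(trimethylsilyloxy)-1a,6b-dihydro-1H-cyclopropa[b]benzofuran | COc1cc(OC)c2c(c1)OC1C(Br)(Br)C12O[Si](C)(C)C
F5 | step 5 | 3-bromo-5,7-dimethoxy-4H-chromen-4-one | COc1cc(OC)c2c(=O)c(Br)coc2c1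
F6 | step 7 | (2S)-2-{3-[5,7-dihydroxy-2-(4-hydroxyphenyl)-4-oxo-4H-chromen-8-yl]-4-methoxyphenyl}-5,7-dimethoxychroman-4-one | COc1cc(OC)c2c(c1)O[C@H](c1ccc(OC)c(-c3c(O)cc(O)c4c(=O)cc(-c5ccc(O)cc5)oc34)c1)CC2=O
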